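**Plan**
- Enabling feature: ring C of the isoquinoline (C4a, C5, C6, C7, C8, C8a) is a phenol. Its oxygen sits on C8, between the fusion carbon C8a and the naphthyl-bearing C7. A 2,5-disubstituted furan supplies C4a, C5, C6, C7 and that oxygen, and a terminal alkyne supplies C8a and C8.
- Cuts, in retrosynthetic order: ring D goes back to its N-tosyl tetrahydro form. C4a–C8a and C7–C8 are cut together (furan plus alkyne). Then come N–C1, C4–furan, the furan–C1' bond, and ring B of the naphthalene (C3'–C4', C1'–C2', C1'–C8a').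
- Forward order: ring A is bought as an aryl bromide and ring B is grown on it by benzannulation. The furan is coupled to C1', and the chain C4–C3–N–C1–alkyne is joined in two steps. Rings C and D close together under gold, and ring D is aromatised last.
- Stereochemistry: the target holds only the C7–C1' axis, which becomes stereogenic without control when ring C grows around it. The wanted atropisomer is taken at the end on a chiral phase. C3 (from the (S)-aziridine, untouched) and C1 (from (S)-but-3-yn-2-ol, inverted) only keep the intermediates defined and vanish in steps 9 and 10.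

Key step: step 7

Assumption: the structure is taken as drawn (free hydroxyls on C8 and C5', methoxy on C4'); the line notation does not show the axis, which is taken as M, the mirror image of the axis of dioncophylline A, to be confirmed by circular dichroism after step 11.

Locants of the target (C1–C8a, C1'–C8a') are used for all intermediates. Ring A is C5'–C8', ring B is C1'–C4', ring C is the isoquinoline carbocycle and ring D is the nitrogen ring. Compounds 1, 2, 6, 10, 12 and 15 are catalogue items.

**Step 1**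
Reactants: 1 1-(benzyloxy)-2-bromobenzene; 2 hexacarbonylchromium, Cr(CO)6
Product: 5 pentacarbonyl{[2-(benzyloxy)phenyl](methoxy)methylidene}chromium, via 2-(benzyloxy)phenyllithium 3 (not isolated), via lithium acylpentacarbonylchromate 4 (not isolated)
Conditions: n-BuLi, THF, −78 °C; Cr(CO)6, −78 °C → rt; Me3OBF4, CH2Cl2, rt
Reagents that add atoms: trimethyloxonium tetrafluoroborate, C[O+](C)C.F[B-](F)(F)F
Why: Bromine–lithium exchange, addition of the aryllithium to a carbonyl ligand of zerovalent chromium and O-methylation of the resulting acyl chromate make up the standard Fischer carbene synthesis, and at −78 °C the exchange is far faster than any attack of n-BuLi on the benzyl ether.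

**Step 2**
Reactants: 5 pentacarbonyl{[2-(benzyloxy)phenyl](methoxy)methylidene}chromium; 6 propyne
Product: 8 5-(benzyloxy)-4-methoxy-2-methylnaphthalen-1-ol, via tricarbonylchromium-bound naphthol 7 (not isolated)
Conditions: propyne (3 equiv), THF, 50 °C, sealed tube; then air, Et2O, rt, 30 min
Reagents that add atoms: none
Why: In this Dötz benzannulation the alkyne and one CO insert and the resulting ketene closes onto the only free ortho carbon of ring A, so that ring B forms with the methyl-bearing alkyne carbon next to the new C1' hydroxyl (the normal orientation for terminal alkynes) and the carbene methoxy at C4' peri to the benzyloxy group.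

**Step 3**
Reactants: 8 5-(benzyloxy)-4-methoxy-2-methylnaphthalen-1-ol
Product: 9 5-(benzyloxy)-4-methoxy-2-methylnaphthalen-1-yl trifluoromethanesulfonate
Conditions: Tf2O, pyridine, CH2Cl2, 0 °C
Reagents that add atoms: trifluoromethanesulfonic anhydride, O=S(=O)(OS(=O)(=O)C(F)(F)F)C(F)(F)F
Why: O-Sulfonylation of a naphthol with Tf2O and pyridine is routine, stops the oxidation-prone hydroquinone monoether from going to the quinone and turns C1' into a cross-coupling site.

**Step 4**
Reactants: 9 5-(benzyloxy)-4-methoxy-2-methylnaphthalen-1-yl trifluoromethanesulfonate; 10 furan-2-ylboronic acid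
Product: 11 2-[5-(benzyloxy)-4-methoxy-2-methylnaphthalen-1-yl]furan
Conditions: Pd(OAc)2 (5 mol %), SPhos (10 mol %), K3PO4, THF/H2O, 60 °C
Reagents that add atoms: none
Why: Suzuki–Miyaura coupling of an aryl triflate should succeed here because the bulky, electron-rich biarylphosphine drives oxidative addition into the hindered C1'–O bond while the small five-membered partner keeps transmetalation and reductive elimination easy, an excess of 10 making up for protodeboronation.

**Step 5**
Reactants: 11 2-[5-(benzyloxy)-4-methoxy-2-methylnaphthalen-1-yl]furan; 12 (S)-2-methyl-1-(4-methylbenzenesulfonyl)aziridine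
Product: 14 N-[(2S)-1-{5-[5-(benzyloxy)-4-methoxy-2-methylnaphthalen-1-yl]furan-2-yl}propan-2-yl]-4-methylbenzenesulfonamide, via 5-naphthylfuran-2-yllithium 13 (not isolated)
Conditions: n-BuLi, THF, −78 → 0 °C; then 12, −78 °C → rt; aq NH4Cl
Reagents that add atoms: none
Why: The only free α-position of the 2-arylfuran is its most acidic C–H (furan α-lithiation), and the furyllithium opens the N-sulfonyl aziridine by SN2 attack at the unsubstituted carbon, so the C3 centre is not touched and stays S.

**Step 6**
Reactants: 14 N-[(2S)-1-{5-[5-(benzyloxy)-4-methoxy-2-methylnaphthalen-1-yl]furan-2-yl}propan-2-yl]-4-methylbenzenesulfonamide; 15 (S)-but-3-yn-2-ol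
Product: 16 N-[(2R)-but-3-yn-2-yl]-N-[(2S)-1-{5-[5-(benzyloxy)-4-methoxy-2-methylnaphthalen-1-yl]furan-2-yl}propan-2-yl]-4-methylbenzenesulfonamide
Conditions: PBu3, ADDP, toluene, 0 °C → rt
Reagents that add atoms: none
Why: Mitsunobu N-alkylation of a sulfonamide, run with the ADDP/PBu3 couple that is made for weakly acidic and hindered N–H partners, displaces the slim, SN2-active propargylic oxyphosphonium group with inversion and so sets C1 as R.

**Step 7**
Reactants: 16 N-[(2R)-but-3-yn-2-yl]-N-[(2S)-1-{5-[5-(benzyloxy)-4-methoxy-2-methylnaphthalen-1-yl]furan-2-yl}propan-2-yl]-4-methylbenzenesulfonamide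
Product: 19 (1R,3S)-7-[5-(benzyloxy)-4-methoxy-2-methylnaphthalen-1-yl]-1,3-dimethyl-2-(4-methylbenzenesulfonyl)-1,2,3,4-tetrahydroisoquinolin-8-ol, via oxepine 17 (not isolated), via arene oxide 18 (not isolated)
Conditions: dichloro(pyridine-2-carboxylato)gold, AuCl2(C6H4NO2) (5 mol %), MeCN, rt → 45 °C
Reagents that add atoms: none
Why: Trivalent gold binds the terminal alkyne and furan C2 (the future C4a) attacks its internal carbon (the future C8a) in a 6-exo-dig closure of ring D, giving a cyclopropyl gold carbene that opens, with cleavage of the furan C2–O bond, to a dienone carbene. The aryl ketone oxygen then adds to the carbene carbon (the future C8), releasing the catalyst and oxepine 17, whose disrotatory 6π electrocyclisation to arene oxide 18 makes the C7–C8 bond and so closes ring C. Ionisation of the C7–O bond, which leaves the cation on the aryl-bearing carbon, and loss of the C8 proton give the phenol, so the oxygen can end only on C8, between C8a and C7. This is the Hashmi phenol synthesis, known for N-tosyl tethers of this length (tetrahydroisoquinolin-8-ols) and for furans with bulky 5-aryl groups. No carbon stereocentre is made and C1 and C3 are untouched, while the C7–C1' axis becomes stereogenic here without control, so both atropisomers are expected and are carried on together. The chemoselectivity needed, furan rather than the electron-rich naphthalene as nucleophile, is secured by the four-atom tether, which brings only furan C2 within reach of the alkyne, and the picolinate ligand should keep trivalent gold from being reduced during the slower six-ring closure.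

**Step 8**
Reactants: 19 (1R,3S)-7-[5-(benzyloxy)-4-methoxy-2-methylnaphthalen-1-yl]-1,3-dimethyl-2-(4-methylbenzenesulfonyl)-1,2,3,4-tetrahydroisoquinolin-8-ol
Product: 20 (1R,3S)-8-(benzyloxy)-7-[5-(benzyloxy)-4-methoxy-2-methylnaphthalen-1-yl]-1,3-dimethyl-2-(4-methylbenzenesulfonyl)-1,2,3,4-tetrahydroisoquinoline
Conditions: BnBr, Cs2CO3, DMF, rt
Reagents that add atoms: benzyl bromide, BrCc1ccccc1
Why: Williamson etherification with a mild base caps the C8 oxygen, since a free phenoxide in step 9 would lower the acidity of C1–H and could expel the sulfonamide from C1 by way of an ortho-quinone methide, and the new benzyl group leaves together with the C5' one in step 10.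

**Step 9**
Reactants: 20 (1R,3S)-8-(benzyloxy)-7-[5-(benzyloxy)-4-methoxy-2-methylnaphthalen-1-yl]-1,3-dimethyl-2-(4-methylbenzenesulfonyl)-1,2,3,4-tetrahydroisoquinoline
Product: 21 (3S)-8-(benzyloxy)-7-[5-(benzyloxy)-4-methoxy-2-methylnaphthalen-1-yl]-1,3-dimethyl-3,4-dihydroisoquinoline
Conditions: KOtBu, DMSO, Ar, rt → 50 °C
Reagents that add atoms: none
Why: Base-induced 1,2-elimination (E2) of toluenesulfinate from an N-sulfonyl benzylic amine, the reaction that turns N-tosyl di- and tetrahydroisoquinolines into their C=N forms, removes the tosyl group and raises ring D by one oxidation level at once, erasing C1, while abstraction of C3–H instead would give an imine tautomer that ends in the same isoquinoline.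

**Step 10**
Reactants: 21 (3S)-8-(benzyloxy)-7-[5-(benzyloxy)-4-methoxy-2-methylnaphthalen-1-yl]-1,3-dimethyl-3,4-dihydroisoquinoline
Product: 23 7-(5-hydroxy-4-methoxy-2-methylnaphthalen-1-yl)-1,3-dimethylisoquinolin-8-ol as a mixture of both atropisomers, via dibenzyl ether isoquinoline 22 (not isolated)
Conditions: 10% Pd/C, mesitylene, reflux, Ar; then cool, add MeOH, H2 (1 atm), rt
Reagents that add atoms: none
Why: Dehydrogenation of a 3,4-dihydroisoquinoline over hot Pd/C is the classical last step of isoquinoline syntheses and erases C3, the benzyl ethers act as acceptors for part of the hydrogen released, and the hydrogen atmosphere then completes the hydrogenolysis, so that partly debenzylated material converges on one product.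

**Step 11**
Reactants: 23 7-(5-hydroxy-4-methoxy-2-methylnaphthalen-1-yl)-1,3-dimethylisoquinolin-8-ol as a mixture of both atropisomers
Product: 24 ent-dioncophylleine A, M-configured 7-(5-hydroxy-4-methoxy-2-methylnaphthalen-1-yl)-1,3-dimethylisoquinolin-8-ol
Conditions: HPLC on cellulose tris(3,5-dimethylphenylcarbamate) (Chiralcel OD-H), n-hexane/i-PrOH/Et2NH, rt
Reagents that add atoms: none
Why: The axis is flanked by the C8 hydroxyl, the C2' methyl and the peri position C8', which should make the atropisomers stable at room temperature, so resolution by chromatography on a cellulose carbamate phase, the usual method for naphthylisoquinolines without stereocentres, should deliver the M enantiomer, identified by its circular dichroism spectrum.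

**Compound list**
1 | 1-(benzyloxy)-2-bromobenzene | Brc1ccccc1OCc1ccccc1 | starting material
2 | hexacarbonylchromium | [Cr].[C-]#[O+].[C-]#[O+].[C-]#[O+].[C-]#[O+].[C-]#[O+].[C-]#[O+] | starting material
3 | 2-(benzyloxy)phenyllithium | [Li]c1ccccc1OCc1ccccc1 | intermediate
4 | lithium [2-(benzyloxy)benzoyl]pentacarbonylchromate | [Li+].[O-]C(=[Cr])c1ccccc1OCc1ccccc1.[C-]#[O+].[C-]#[O+].[C-]#[O+].[C-]#[O+].[C-]#[O+] | intermediate
5 | pentacarbonyl{[2-(benzyloxy)phenyl](methoxy)methylidene}chromium | COC(=[Cr])c1ccccc1OCc1ccccc1.[C-]#[O+].[C-]#[O+].[C-]#[O+].[C-]#[O+].[C-]#[O+] | intermediate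
6 | propyne | CC#C | starting material
7 | tricarbonyl[η6-5-(benzyloxy)-4-methoxy-2-methylnaphthalen-1-ol]chromium | COc1cc(C)c(O)c2cccc(OCc3ccccc3)c12.[Cr].[C-]#[O+].[C-]#[O+].[C-]#[O+] | intermediate
8 | 5-(benzyloxy)-4-methoxy-2-methylnaphthalen-1-ol | COc1cc(C)c(O)c2cccc(OCc3ccccc3)c12 | intermediate
9 | 5-(benzyloxy)-4-methoxy-2-methylnaphthalen-1-yl trifluoromethanesulfonate | COc1cc(C)c(OS(=O)(=O)C(F)(F)F)c2cccc(OCc3ccccc3)c12 | intermediate
10 | furan-2-ylboronic acid | OB(O)c1ccco1 | starting material
11 | 2-[5-(benzyloxy)-4-methoxy-2-methylnaphthalen-1-yl]furan | COc1cc(C)c(-c2ccco2)c2cccc(OCc3ccccc3)c12 | intermediate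
12 | (S)-2-methyl-1-(4-methylbenzenesulfonyl)aziridine | C[C@H]1CN1S(=O)(=O)c1ccc(C)cc1 | starting material
13 | {5-[5-(benzyloxy)-4-methoxy-2-methylnaphthalen-1-yl]furan-2-yl}lithium | COc1cc(C)c(-c2ccc([Li])o2)c2cccc(OCc3ccccc3)c12 | intermediate
14 | N-[(2S)-1-{5-[5-(benzyloxy)-4-methoxy-2-methylnaphthalen-1-yl]furan-2-yl}propan-2-yl]-4-methylbenzenesulfonamide | Cc1ccc(cc1)S(=O)(=O)N[C@@H](C)Cc1ccc(-c2c(C)cc(OC)c3c(OCc4ccccc4)cccc23)o1 | intermediate
15 | (S)-but-3-yn-2-ol | C#C[C@H](C)O | starting material
16 | N-[(2R)-but-3-yn-2-yl]-N-[(2S)-1-{5-[5-(benzyloxy)-4-methoxy-2-methylnaphthalen-1-yl]furan-2-yl}propan-2-yl]-4-methylbenzenesulfonamide | C#C[C@@H](C)N(S(=O)(=O)c1ccc(C)cc1)[C@@H](C)Cc1ccc(-c2c(C)cc(OC)c3c(OCc4ccccc4)cccc23)o1 | intermediate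
17 | oxepine isomer of 19: ring D closed (1R,3S), oxygen bridging C7 and C8 in a seven-membered ring, C8=C8a, C4a=C5 and C6=C7 double bonds | C[C@H]1CC2=CC=C(c3c(C)cc(OC)c4c(OCc5ccccc5)cccc34)OC=C2[C@@H](C)N1S(=O)(=O)c1ccc(C)cc1 | intermediate
18 | 7,8-arene oxide isomer of 19: (1R,3S), epoxide on C7–C8, C4a=C8a and C5=C6 double bonds, C7/C8 configuration not controlled | C[C@H]1CC2=C(C3OC3(c3c(C)cc(OC)c4c(OCc5ccccc5)cccc34)C=C2)[C@@H](C)N1S(=O)(=O)c1ccc(C)cc1 | intermediate
19 | (1R,3S)-7-[5-(benzyloxy)-4-methoxy-2-methylnaphthalen-1-yl]-1,3-dimethyl-2-(4-methylbenzenesulfonyl)-1,2,3,4-tetrahydroisoquinolin-8-ol (both atropisomers) | C[C@H]1Cc2ccc(-c3c(C)cc(OC)c4c(OCc5ccccc5)cccc34)c(O)c2[C@@H](C)N1S(=O)(=O)c1ccc(C)cc1 | intermediate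
20 | (1R,3S)-8-(benzyloxy)-7-[5-(benzyloxy)-4-methoxy-2-methylnaphthalen-1-yl]-1,3-dimethyl-2-(4-methylbenzenesulfonyl)-1,2,3,4-tetrahydroisoquinoline | C[C@H]1Cc2ccc(-c3c(C)cc(OC)c4c(OCc5ccccc5)cccc34)c(OCc3ccccc3)c2[C@@H](C)N1S(=O)(=O)c1ccc(C)cc1 | intermediate
21 | (3S)-8-(benzyloxy)-7-[5-(benzyloxy)-4-methoxy-2-methylnaphthalen-1-yl]-1,3-dimethyl-3,4-dihydroisoquinoline | C[C@H]1Cc2ccc(-c3c(C)cc(OC)c4c(OCc5ccccc5)cccc34)c(OCc3ccccc3)c2C(C)=N1 | intermediate
22 | 8-(benzyloxy)-7-[5-(benzyloxy)-4-methoxy-2-methylnaphthalen-1-yl]-1,3-dimethylisoquinoline | Cc1cc2ccc(-c3c(C)cc(OC)c4c(OCc5ccccc5)cccc34)c(OCc3ccccc3)c2c(C)n1 | intermediate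
23 | 7-(5-hydroxy-4-methoxy-2-methylnaphthalen-1-yl)-1,3-dimethylisoquinolin-8-ol, both atropisomers | COc1cc(C)c(-c2ccc3cc(C)nc(C)c3c2O)c2cccc(O)c12 | intermediate
24 | ent-dioncophylleine A, M atropisomer of 23 | COc1cc(C)c(-c2ccc3cc(C)nc(C)c3c2O)c2cccc(O)c12 | target

**Total step count:** 11. **Longest linear sequence:** 11 (1 → 24); every other building block is bought.

**Steps most likely to fail**

**Step 7.**
- What may go wrong: the gold catalyst may be reduced to metal before the slow six-ring closure is complete. Crowding next to the naphthyl group may also hold back oxygen transfer to C8 and the closure of ring C.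
- Fallback approach: the gold-catalysed ring construction is kept but run on a furan without the naphthyl group, and the axis is made afterwards by cross-coupling. It sets out from 12, 15 and 9 and returns at 20.
- Furan is lithiated (n-BuLi, THF) and opens 12 to N-[(2S)-1-(furan-2-yl)propan-2-yl]-4-methylbenzenesulfonamide F1.
- Mitsunobu alkylation with 15 as in step 6 gives N-[(2R)-but-3-yn-2-yl]-N-[(2S)-1-(furan-2-yl)propan-2-yl]-4-methylbenzenesulfonamide F2.
- The catalyst of step 7 should convert this into (1R,3S)-1,3-dimethyl-2-(4-methylbenzenesulfonyl)-1,2,3,4-tetrahydroisoquinolin-8-ol F3.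
- Amine-mediated ortho-bromination (NBS, i-Pr2NH, CH2Cl2) gives (1R,3S)-7-bromo-1,3-dimethyl-2-(4-methylbenzenesulfonyl)-1,2,3,4-tetrahydroisoquinolin-8-ol F4.
- Benzylation as in step 8 gives (1R,3S)-8-(benzyloxy)-7-bromo-1,3-dimethyl-2-(4-methylbenzenesulfonyl)-1,2,3,4-tetrahydroisoquinoline F5.
- Triflate 9 is converted by Miyaura borylation (B2pin2, PdCl2(dppf), KOAc, dioxane) into 2-[5-(benzyloxy)-4-methoxy-2-methylnaphthalen-1-yl]-4,4,5,5-tetramethyl-1,3,2-dioxaborolane F6.
- Suzuki–Miyaura coupling of F5 with F6 (Pd(OAc)2, SPhos, K3PO4, toluene/H2O, 100 °C) gives 20.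

**Step 6.**
- What may go wrong: displacement between two secondary centres may be so slow that the activated alcohol is lost by elimination or is captured by the reduced azo reagent.
- Fallback approach: the amine is built by reductive amination at C3 in place of substitution at C1. It sets out from 11 (lithiated to 13 as in step 5) and returns at 16.
- Compound 13 opens racemic 2-methyloxirane to 1-{5-[5-(benzyloxy)-4-methoxy-2-methylnaphthalen-1-yl]furan-2-yl}propan-2-ol F7.
- Dess–Martin periodinane gives 1-{5-[5-(benzyloxy)-4-methoxy-2-methylnaphthalen-1-yl]furan-2-yl}propan-2-one F8.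
- Commercial (R)-but-3-yn-2-amine with Ti(OiPr)4 and then NaBH4 gives (2R)-N-(1-{5-[5-(benzyloxy)-4-methoxy-2-methylnaphthalen-1-yl]furan-2-yl}propan-2-yl)but-3-yn-2-amine F9 as both C3 epimers.
- TsCl, pyridine and DMAP give 16 together with its C3 epimer N-[(2R)-but-3-yn-2-yl]-N-[(2R)-1-{5-[5-(benzyloxy)-4-methoxy-2-methylnaphthalen-1-yl]furan-2-yl}propan-2-yl]-4-methylbenzenesulfonamide F10.
- F10 can be taken through steps 7 to 10 alongside 16, since both converge at 22.

**Step 9.**
- What may go wrong: proton abstraction at the crowded C1 (or at the non-benzylic C3) may be too slow, so that the sulfonamide survives or the benzyl ethers begin to degrade in the strongly basic medium.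
- Fallback approach: elimination is replaced by reductive N–S cleavage. It sets out from 20 and returns at 22.
- Magnesium turnings in methanol with sonication should give (1R,3S)-8-(benzyloxy)-7-[5-(benzyloxy)-4-methoxy-2-methylnaphthalen-1-yl]-1,3-dimethyl-1,2,3,4-tetrahydroisoquinoline F11.
- Under the Pd/C, mesitylene conditions of step 10, F11 loses two molecules of hydrogen, a dehydrogenation well known for 1,3-dimethyltetrahydroisoquinolines of this alkaloid family. This gives 22, which is then hydrogenolysed in the same flask.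

**Further compounds**
F1 | step 7 | N-[(2S)-1-(furan-2-yl)propan-2-yl]-4-methylbenzenesulfonamide | Cc1ccc(cc1)S(=O)(=O)N[C@@H](C)Cc1ccco1
F2 | step 7 | N-[(2R)-but-3-yn-2-yl]-N-[(2S)-1-(furan-2-yl)propan-2-yl]-4-methylbenzenesulfonamide | C#C[C@@H](C)N(S(=O)(=O)c1ccc(C)cc1)[C@@H](C)Cc1ccco1
F3 | step 7 | (1R,3S)-1,3-dimethyl-2-(4-methylbenzenesulfonyl)-1,2,3,4-tetrahydroisoquinolin-8-ol | C[C@H]1Cc2cccc(O)c2[C@@H](C)N1S(=O)(=O)c1ccc(C)cc1
F4 | step 7 | (1R,3S)-7-bromo-1,3-dimethyl-2-(4-methylbenzenesulfonyl)-1,2,3,4-tetrahydroisoquinolin-8-ol | C[C@H]1Cc2ccc(Br)c(O)c2[C@@H](C)N1S(=O)(=O)c1ccc(C)cc1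
F5 | step 7 | (1R,3S)-8-(benzyloxy)-7-bromo-1,3-dimethyl-2-(4-methylbenzenesulfonyl)-1,2,3,4-tetrahydroisoquinoline | C[C@H]1Cc2ccc(Br)c(OCc3ccccc3)c2[C@@H](C)N1S(=O)(=O)c1ccc(C)cc1
F6 | step 7 | 2-[5-(benzyloxy)-4-methoxy-2-methylnaphthalen-1-yl]-4,4,5,5-tetramethyl-1,3,2-dioxaborolane | COc1cc(C)c(B2OC(C)(C)C(C)(C)O2)c2cccc(OCc3ccccc3)c12
F7 | step 6 | 1-{5-[5-(benzyloxy)-4-methoxy-2-methylnaphthalen-1-yl]furan-2-yl}propan-2-ol (racemic) | CC(O)Cc1ccc(-c2c(C)cc(OC)c3c(OCc4ccccc4)cccc23)o1
F8 | step 6 | 1-{5-[5-(benzyloxy)-4-methoxy-2-methylnaphthalen-1-yl]furan-2-yl}propan-2-one | CC(=O)Cc1ccc(-c2c(C)cc(OC)c3c(OCc4ccccc4)cccc23)o1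
F9 | step 6 | (2R)-N-(1-{5-[5-(benzyloxy)-4-methoxy-2-methylnaphthalen-1-yl]furan-2-yl}propan-2-yl)but-3-yn-2-amine (both C3 epimers) | C#C[C@@H](C)NC(C)Cc1ccc(-c2c(C)cc(OC)c3c(OCc4ccccc4)cccc23)o1
F10 | step 6 | N-[(2R)-but-3-yn-2-yl]-N-[(2R)-1-{5-[5-(benzyloxy)-4-methoxy-2-methylnaphthalen-1-yl]furan-2-yl}propan-2-yl]-4-methylbenzenesulfonamide | C#C[C@@H](C)N(S(=O)(=O)c1ccc(C)cc1)[C@H](C)Cc1ccc(-c2c(C)cc(OC)c3c(OCc4ccccc4)cccc23)o1
F11 | step 9 | (1R,3S)-8-(benzyloxy)-7-[5-(benzyloxy)-4-methoxy-2-methylnaphthalen-1-yl]-1,3-dimethyl-1,2,3,4-tetrahydroisoquinoline | C[C@H]1Cc2ccc(-c3c(C)cc(OC)c4c(OCc5ccccc5)cccc34)c(OCc3ccccc3)c2[C@@H](C)N1
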